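## Structural features

The target is an acyclic lignan of the dibenzylbutanediol type. Two identical 4-hydroxy-3,5-dimethoxyphenyl rings are each joined through a benzylic methylene (C7, C7') to a four-carbon chain C9–C8–C8'–C9' that ends in a primary alcohol on both sides. The only stereocentres, C8 and C8', are adjacent, both R and related by a C2 axis, so the molecule is the chiral diastereomer and must be kept apart from the meso form. There is no ring other than the two arenes, so no cyclic bias helps the stereocontrol. The free, electron-rich phenols are easily oxidised, and the 1,4-diol can close to a tetrahydrofuran under acid; the phenols are therefore masked until the end and strong acid is avoided. The real difficulty is absolute and relative control at two neighbouring, constitutionally identical acyclic centres whose arms (CH2–aryl, CH2OH, H) differ little in size. The key step uses the fact that C8 is bonded to C7H2–aryl, to C8' and to the one-carbon arm C9. A vinyl group can therefore supply C7 and C8: it takes the aryl ring at its terminus and C8' at its inner carbon, while boron stays on C8 as the handle for C9.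

## Logic of the disconnections

14 back to 13. The three O–CH2Ph bonds are cut (two phenolic, one on O9'). The phenols are oxidation-prone and O9' has to stay distinct from boron during the assembly; one protecting group type allows a single neutral final operation. The gain is a robust, non-polar penultimate compound. The demand is that hydrogenolysis also removes the slower alkyl benzyl ether without acid.

13 back to 10 (through 12 and 11). The C9–O and C8–C9 bonds are cut. A hydroxymethyl group on a stereocentre is the retron of a one-carbon homologation of a secondary boronate followed by oxidation, and both events retain configuration. The gain is that boron sits directly on C8, so C8 becomes the product of a boron-based C–C bond formation. The demand is that a short-lived carbenoid is captured by a hindered boron.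

10 back to 7, 8 and 2 (through 9). The C8–C8' bond and the aryl–C7 bond are cut. This splits the molecule at the bond between the two stereocentres into one half that already carries C8', a two-carbon unit, and an aryl bromide. With boron ranked below carbon, 7 is S and 10 is 2R,3R; both map onto the R,R target through retentive events only. The demand is threefold: the metallate shift must outrun direct vinyl transfer, the catalyst must set C8 as R next to the existing centre, and the four-coordinate boron must not expel the β-benzyloxy group.

7 back to 5 and 6. The C8'–B and C7'–H bonds are cut. A boronate one carbon away from an arene is the retron of an enantioselective copper–boron addition to a styrene-type alkene. The gain is an achiral precursor. The demand is boron on the non-benzylic carbon, one alkene face, and no loss of the allylic oxygen.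

5 back to 2 and 4. The aryl–C7' bond is cut. Cutting here lets 2 serve as the source of both aryl rings and shortens the sequence relative to an aldehyde homologation–reduction–etherification line. The demand is clean retention of the E geometry, which fixes the sense of induction in the next step.

4 back to 3, and 2 back to 1. The C–B and C–H bonds across a terminal alkyne, and one O–CH2Ph bond, are cut. Both go back to commercial materials in one step each; the only demand is linear, syn hydroboration.

## Other disconnections considered

Alternative 1: The cut runs through C7'–C8' and C7–C8 at once; the C8–C8' bond is already present in (5R)-5-menthyloxyfuran-2(5H)-one A2. In the forward step the lithium derivative of 2-(4-benzyloxy-3,5-dimethoxyphenyl)-1,3-dithiane A1 would add to C4 of A2 on the face away from the menthyloxy group. The lactone enolate would then be benzylated by 2-(benzyloxy)-5-(bromomethyl)-1,3-dimethoxybenzene A3 trans to the new substituent, giving the all-trans lactone A4.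
- In its favour: two C–C bonds and both stereocentres arise in one flask under substrate control from an inexpensive acetal auxiliary, and this addition–alkylation is a well-tried entry to dibenzylbutyrolactone lignans. On reliability of stereocontrol it is the better plan.
- Against it here: A1, A2 and A3 each have to be made (about two, two and three steps). After A4 the sulfur must be removed reductively, the lactone acetal reduced to the diol, and the benzyl ethers cleaved. Raney Ni could attack the benzyl ethers unevenly, and sulfur residues could slow the final Pd/C step. The chirality source is stoichiometric.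
- Comparison: about eleven steps in total and a longest sequence of about seven, against seven and six for the chosen plan. It uses polar enolate chemistry of proven scope where the chosen plan uses a catalytic metallate shift near the edge of its scope. It is safer in the key step, but longer and less convergent.

Alternative 2: The cut runs through both aryl–C7 bonds and leaves a C2-symmetric six-carbon core that already holds C8, C8', C9 and C9', as the bis(redox-active ester) A5. In the forward step, reductive nickel electrocatalysis (NiBr2 with a bipyridine ligand, sacrificial anode) would remove two CO2 from A5 and couple both primary radicals with 2 to give A6.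
- In its favour: it uses the symmetry of the target fully, attaching the same bromide 2 twice in one operation. No stereocentre is formed or touched in the key step, a point on which it is better than the chosen plan. The end-game would be only desilylation and hydrogenolysis.
- Against it here: the stereochemical problem moves into the synthesis of A5, which would need about five steps of its own (setting two centres on a ring, reduction, silylation, oxidative ring cleavage, activation). Two radical couplings must succeed on one molecule, so any loss per site (premature reduction of the radical, dimerisation) counts twice. An electron-rich aryl bromide is a slow partner in reductive nickel coupling. Two kinds of protecting group must be removed.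
- Comparison: about nine steps with a longest sequence of about eight, so it is not shorter. It is stereochemically neutral and radical in mechanism, where the chosen plan is organometallic and stereodefining.

Alternative 3: The cut runs through aryl–C7 and C7'–C8' and leads to the bicyclic cyclopropane lactone A7, methyl (1S,5R)-2-oxo-3-oxabicyclo[3.1.0]hexane-1-carboxylate, in which C8 is a chiral-pool centre. In the forward step the arylmagnesium bromide A8 (from 2) with catalytic CuI would open the activated cyclopropane at its CH2 by homoconjugate addition. The malonate-type enolate would then be benzylated by A3 to give A9 with the benzyl groups trans.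
- In its favour: A7 is reachable in one step from cheap chiral-pool material with no chiral catalyst, and two C–C bonds form in one flask. The second centre is later fixed by the thermodynamic preference for the trans lactone. On cost and on security of absolute configuration it is at least the equal of the chosen plan.
- Against it here: three further operations follow A9. These are loss of the ester group (the step in which C8' is really set, so some cis lactone may persist), hydride reduction, and hydrogenolysis. A3 costs three steps. The opening must select the cyclopropane CH2 over two carbonyl groups and the lactone CH2–O.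
- Comparison: about nine steps with a longest sequence of about seven. The chosen plan is shorter and reaches the diol without a redox detour, but depends on a less proven key step.

Key step: step 5

Assumption: the antipodes of the two chiral ligands (the carbene on copper in step 4 and the Mandyphos ligand on palladium in step 5) are to be those expected to give 7 as S and C8 of 10 as R; if a pilot run shows the opposite sense for either, its mirror-image ligand is used and nothing else changes.

## Route

Step 1
Reactants: 1 4-bromo-2,6-dimethoxyphenol
Product: 2 2-(benzyloxy)-5-bromo-1,3-dimethoxybenzene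
Conditions: BnBr, K2CO3, DMF, 60 °C
Reagents that add atoms: benzyl bromide, BrCc1ccccc1
Why: Williamson ether synthesis; the phenoxide formed by K2CO3 displaces bromide from benzyl bromide, and the aryl C–Br bond is inert under these conditions.

Step 2
Reactants: 3 benzyl propargyl ether
Product: 4 (E)-2-[3-(benzyloxy)prop-1-en-1-yl]-4,4,5,5-tetramethyl-1,3,2-dioxaborolane
Conditions: pinacolborane, Cp2Zr(H)Cl (5 mol%), Et3N (10 mol%), neat, 60 °C
Reagents that add atoms: pinacolborane, [H]B1OC(C)(C)C(C)(C)O1
Why: Zirconium-hydride-catalysed hydroboration of a terminal alkyne; syn hydrozirconation puts the metal on the terminal carbon and exchange with pinacolborane gives the linear E alkenyl boronate, with the ether oxygen too remote to eliminate.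

Step 3
Reactants: 2 2-(benzyloxy)-5-bromo-1,3-dimethoxybenzene, 4 (E)-2-[3-(benzyloxy)prop-1-en-1-yl]-4,4,5,5-tetramethyl-1,3,2-dioxaborolane
Product: 5 2-(benzyloxy)-5-[(E)-3-(benzyloxy)prop-1-en-1-yl]-1,3-dimethoxybenzene
Conditions: Pd(dppf)Cl2 (3 mol%), K3PO4, 1,4-dioxane–H2O, 80 °C
Reagents that add atoms: none
Why: Suzuki–Miyaura coupling of an aryl bromide with an alkenyl boronate, which transfers the alkenyl group with retention of the E geometry; a benzyl ether is too poor a leaving group to ionise at the allylic position.

Step 4
Reactants: 5 2-(benzyloxy)-5-[(E)-3-(benzyloxy)prop-1-en-1-yl]-1,3-dimethoxybenzene, 6 bis(pinacolato)diboron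
Product: 7 (S)-2-[1-(benzyloxy)-3-(4-benzyloxy-3,5-dimethoxyphenyl)propan-2-yl]-4,4,5,5-tetramethyl-1,3,2-dioxaborolane
Conditions: CuCl (5 mol%), chiral C1-symmetric sulfonate-bearing imidazolinium salt (carbene precursor, antipode giving S, 5 mol%), KOt-Bu (20 mol%), MeOH (2 equiv), THF, −50 → −15 °C
Reagents that add atoms: none
Why: Copper-catalysed enantioselective protoboration of a β-substituted styrene, chosen with a carbene ligand because this ligand class is the one established for copper–boron addition to 1,2-disubstituted aryl alkenes; the carbene–Cu–B(pin) species adds syn with boron on the carbon remote from the arene and copper on the benzylic carbon, methanol then protonates the C–Cu bond, and the chiral carbene selects the face of the E alkene so that C8' is formed as S. In this regioisomer copper is not β to the benzyloxy group, so alkoxide elimination is not open to it.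

Step 5
Reactants: 7 (S)-2-[1-(benzyloxy)-3-(4-benzyloxy-3,5-dimethoxyphenyl)propan-2-yl]-4,4,5,5-tetramethyl-1,3,2-dioxaborolane, 8 vinylmagnesium bromide, 2 2-(benzyloxy)-5-bromo-1,3-dimethoxybenzene
Product: 10 2-[(2R,3R)-1,4-bis(4-benzyloxy-3,5-dimethoxyphenyl)-3-[(benzyloxy)methyl]butan-2-yl]-4,4,5,5-tetramethyl-1,3,2-dioxaborolane, via vinyl boronate complex 9 (not isolated)
Conditions: 8 (1.15 equiv), THF, 0 °C → rt; then 2 (1.1 equiv), Pd(OAc)2 (3 mol%), (Sp,Sp)-Mandyphos [bis(4-methoxy-3,5-dimethylphenyl)phosphino type] (3.6 mol%), NaOTf (2 equiv), THF, 40–60 °C
Reagents that add atoms: none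
Why: Vinylmagnesium bromide adds to the boron of 7 to give the four-coordinate vinyl boronate 9, a step helped by NaOTf. Oxidative addition of 2 to zerovalent palladium and removal of bromide by NaOTf give a cationic aryl complex of divalent palladium that binds the vinyl π bond of 9. This induces a 1,2-metallate shift in which C8' moves from boron to the inner vinyl carbon anti to palladium, and reductive elimination then joins the aryl group to the former vinyl terminus (C7). The closest known reaction type is the enantioselective palladium-catalysed conjunctive cross-coupling of vinyl boron ate complexes with aryl electrophiles, whose scope includes secondary alkyl migrating groups. No ring is closed, so no mode of closure arises. The new stereocentre C8 is controlled by the chiral Mandyphos–palladium complex, which selects the face of the bound vinyl group; C8' migrates with retention, so the product is the 2R,3R boronate. The step needs the metallate shift to outrun direct vinyl transfer to palladium and β-elimination of the benzyloxy group from 9; the halide-free cationic palladium centre, the non-migrating pinacolato oxygens (leaving C8' as the only group able to shift) and pre-formation of 9 in the cold with close to one equivalent of the Grignard reagent secure this.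

Step 6
Reactants: 10 2-[(2R,3R)-1,4-bis(4-benzyloxy-3,5-dimethoxyphenyl)-3-[(benzyloxy)methyl]butan-2-yl]-4,4,5,5-tetramethyl-1,3,2-dioxaborolane
Product: 13 (2R,3R)-4-(benzyloxy)-2,3-bis(4-benzyloxy-3,5-dimethoxybenzyl)butan-1-ol, via chloromethyl boronate complex 11 (not isolated), via primary pinacol boronate 12 (not isolated)
Conditions: BrCH2Cl (3 equiv), n-BuLi (2.5 equiv), THF, −78 °C → rt; then NaOH (2 M aq), H2O2 (30% aq), 0 °C → rt
Reagents that add atoms: bromochloromethane, ClCBr; hydrogen peroxide, OO
Why: Matteson homologation followed by boronate oxidation; LiCH2Cl made in the presence of 10 adds to boron, C8 migrates to the CH2 carbon with loss of chloride and with retention at C8, and alkaline peroxide turns the new primary C–B bond into C–OH. The migration starts only on warming, after the excess carbenoid has decayed, which guards against a second insertion; the aryl and benzyl ethers are inert.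

Step 7
Reactants: 13 (2R,3R)-4-(benzyloxy)-2,3-bis(4-benzyloxy-3,5-dimethoxybenzyl)butan-1-ol
Product: 14 (2R,3R)-2,3-bis(4-hydroxy-3,5-dimethoxybenzyl)butane-1,4-diol (5,5'-dimethoxysecoisolariciresinol)
Conditions: H2 (1 atm), Pd/C (10%), MeOH–EtOAc, rt
Reagents that add atoms: none
Why: Catalytic hydrogenolysis of the two aryl benzyl ethers and the one alkyl benzyl ether; no stereocentre is touched, and the neutral medium avoids acid-promoted closure of the 1,4-diol to a tetrahydrofuran.

## Compound list

1 | 4-bromo-2,6-dimethoxyphenol | COc1cc(Br)cc(OC)c1O | starting material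
2 | 2-(benzyloxy)-5-bromo-1,3-dimethoxybenzene | COc1cc(Br)cc(OC)c1OCc1ccccc1 | intermediate
3 | benzyl propargyl ether | C#CCOCc1ccccc1 | starting material
4 | (E)-2-[3-(benzyloxy)prop-1-en-1-yl]-4,4,5,5-tetramethyl-1,3,2-dioxaborolane | CC1(C)OB(/C=C/COCc2ccccc2)OC1(C)C | intermediate
5 | 2-(benzyloxy)-5-[(E)-3-(benzyloxy)prop-1-en-1-yl]-1,3-dimethoxybenzene | COc1cc(/C=C/COCc2ccccc2)cc(OC)c1OCc1ccccc1 | intermediate
6 | bis(pinacolato)diboron | CC1(C)OB(OC1(C)C)B1OC(C)(C)C(C)(C)O1 | starting material
7 | (S)-2-[1-(benzyloxy)-3-(4-benzyloxy-3,5-dimethoxyphenyl)propan-2-yl]-4,4,5,5-tetramethyl-1,3,2-dioxaborolane | CC1(C)OB(OC1(C)C)[C@H](COCc1ccccc1)Cc1cc(OC)c(OCc2ccccc2)c(OC)c1 | intermediate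
8 | vinylmagnesium bromide | C=C[Mg]Br | starting material
9 | bromomagnesium [(S)-1-(benzyloxy)-3-(4-benzyloxy-3,5-dimethoxyphenyl)propan-2-yl](ethenyl)(pinacolato)borate | C=C[B-]1(OC(C)(C)C(C)(C)O1)[C@H](COCc1ccccc1)Cc1cc(OC)c(OCc2ccccc2)c(OC)c1.[Mg+]Br | intermediate (not isolated)
10 | 2-[(2R,3R)-1,4-bis(4-benzyloxy-3,5-dimethoxyphenyl)-3-[(benzyloxy)methyl]butan-2-yl]-4,4,5,5-tetramethyl-1,3,2-dioxaborolane | COc1cc(C[C@@H](B2OC(C)(C)C(C)(C)O2)[C@H](COCc2ccccc2)Cc2cc(OC)c(OCc3ccccc3)c(OC)c2)cc(OC)c1OCc1ccccc1 | intermediate
11 | lithium (chloromethyl)[(2R,3R)-1,4-bis(4-benzyloxy-3,5-dimethoxyphenyl)-3-[(benzyloxy)methyl]butan-2-yl](pinacolato)borate | COc1cc(C[C@@H]([B-]2(CCl)OC(C)(C)C(C)(C)O2)[C@H](COCc2ccccc2)Cc2cc(OC)c(OCc3ccccc3)c(OC)c2)cc(OC)c1OCc1ccccc1.[Li+] | intermediate (not isolated)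
12 | 2-[(2R,3R)-4-(benzyloxy)-2,3-bis(4-benzyloxy-3,5-dimethoxybenzyl)butyl]-4,4,5,5-tetramethyl-1,3,2-dioxaborolane | COc1cc(C[C@@H](CB2OC(C)(C)C(C)(C)O2)[C@H](COCc2ccccc2)Cc2cc(OC)c(OCc3ccccc3)c(OC)c2)cc(OC)c1OCc1ccccc1 | intermediate (not isolated)
13 | (2R,3R)-4-(benzyloxy)-2,3-bis(4-benzyloxy-3,5-dimethoxybenzyl)butan-1-ol | COc1cc(C[C@@H](CO)[C@H](COCc2ccccc2)Cc2cc(OC)c(OCc3ccccc3)c(OC)c2)cc(OC)c1OCc1ccccc1 | intermediate
14 | (2R,3R)-2,3-bis(4-hydroxy-3,5-dimethoxybenzyl)butane-1,4-diol (5,5'-dimethoxysecoisolariciresinol) | COc1cc(C[C@@H](CO)[C@H](CO)Cc2cc(OC)c(O)c(OC)c2)cc(OC)c1O | target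

## Step count and least certain steps

Total step count: 7. Longest linear sequence: 6 (step 1 or step 2, then steps 3 to 7).

**Step 5 (key step).** Four things are most likely to go wrong.
- The hindered secondary pinacol boronate may be only partly converted into the ate complex by a Grignard reagent.
- Benzyloxide on the carbon next to the four-coordinate boron may be lost by β-elimination during the warm coupling.
- The bulky branched group may shift slowly, so that direct vinyl transfer to palladium (plain cross-coupling) takes over.
- The ligand and the existing C8' centre may be mismatched, which would erode facial selectivity and let the meso-type diastereomer through.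

The fallback replaces the catalytic shift by a reagent-controlled carbenoid homologation. It sets out from 7 (with a side branch from 2) and returns at 10. Bromine–lithium exchange on 2 (n-BuLi, THF, −78 °C) and opening of oxirane would give 2-(4-benzyloxy-3,5-dimethoxyphenyl)ethanol F1. Mitsunobu esterification with 2,4,6-triisopropylbenzoic acid would give 2-(4-benzyloxy-3,5-dimethoxyphenyl)ethyl 2,4,6-triisopropylbenzoate F2. Deprotonation with s-BuLi and (−)-sparteine in Et2O at −78 °C, directed by the ester carbonyl and therefore expected to be faster than benzylic deprotonation, would give the (S)-configured α-lithiated ester F3. Addition of 7 would form the lithium boronate complex F4 with retention at the lithiated carbon. On warming (with MgBr2·OEt2 and MeOH if needed), C8' would migrate with retention while the benzoate leaves with inversion at C8, giving 10 with C8 as R.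

**Step 4.** Three things could go wrong. The copper–boron addition may occur in the opposite sense (boron on the benzylic carbon); this would place copper next to the benzyloxymethyl carbon and lead to loss of benzyloxide, i.e. allylic substitution instead of protoboration. Addition to an electron-rich styrene may be slow. Face selection may be insufficient.

The fallback sets out from 2 and returns at 7, using the ester F2 described under step 5 (made from 2 through F1). s-BuLi with (+)-sparteine would give the (R)-configured α-lithiated ester F5. 2-[(Benzyloxy)methyl]-4,4,5,5-tetramethyl-1,3,2-dioxaborolane F6, made from commercial 2-(bromomethyl)-4,4,5,5-tetramethyl-1,3,2-dioxaborolane and sodium benzyloxide, would add to it to give the lithium boronate complex F7. The 1,2-shift of the benzyloxymethyl group with inversion at the carbenoid carbon would then give 7 as the S boronate, with the regiochemistry fixed by construction.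

**Step 6.** The likely failure is incomplete capture of the thermally fragile LiCH2Cl by the hindered, doubly branched boronate. Unchanged 10 would then be oxidised to a secondary alcohol that has to be separated. If a second addition of carbenoid is needed, 12 can be isolated before oxidation.

The fallback uses a thermally stable carbon nucleophile. It sets out from 10 and returns at 13. Vinylmagnesium bromide 8 in THF–DMSO would give the bromomagnesium vinyl boronate complex F8. Iodine and then NaOMe (Zweifel olefination, retention at C8) would give (3S,4R)-5-(4-benzyloxy-3,5-dimethoxyphenyl)-3-(4-benzyloxy-3,5-dimethoxybenzyl)-4-[(benzyloxy)methyl]pent-1-ene F9. Buffered Lemieux–Johnson cleavage (OsO4 cat., NaIO4, 2,6-lutidine) would give (2R,3R)-4-(benzyloxy)-2,3-bis(4-benzyloxy-3,5-dimethoxybenzyl)butanal F10. This is reduced at once with NaBH4 to 13, so that epimerisation next to the aldehyde has little time to occur.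

## Further compounds

F1 | step 5 | 2-(4-benzyloxy-3,5-dimethoxyphenyl)ethanol | COc1cc(CCO)cc(OC)c1OCc1ccccc1
F2 | step 5 | 2-(4-benzyloxy-3,5-dimethoxyphenyl)ethyl 2,4,6-triisopropylbenzoate | COc1cc(CCOC(=O)c2c(C(C)C)cc(C(C)C)cc2C(C)C)cc(OC)c1OCc1ccccc1
F3 | step 5 | (S)-2-(4-benzyloxy-3,5-dimethoxyphenyl)-1-lithioethyl 2,4,6-triisopropylbenzoate ((−)-sparteine complex) | [Li][C@H](OC(=O)c1c(C(C)C)cc(C(C)C)cc1C(C)C)Cc1cc(OC)c(OCc2ccccc2)c(OC)c1
F4 | step 5 | lithium boronate complex of F3 with 7 | CC1(C)O[B-](OC1(C)C)([C@H](OC(=O)c1c(C(C)C)cc(C(C)C)cc1C(C)C)Cc1cc(OC)c(OCc2ccccc2)c(OC)c1)[C@H](COCc1ccccc1)Cc1cc(OC)c(OCc2ccccc2)c(OC)c1.[Li+]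
F5 | step 4 | (R)-2-(4-benzyloxy-3,5-dimethoxyphenyl)-1-lithioethyl 2,4,6-triisopropylbenzoate ((+)-sparteine complex) | [Li][C@@H](OC(=O)c1c(C(C)C)cc(C(C)C)cc1C(C)C)Cc1cc(OC)c(OCc2ccccc2)c(OC)c1
F6 | step 4 | 2-[(benzyloxy)methyl]-4,4,5,5-tetramethyl-1,3,2-dioxaborolane | CC1(C)OB(COCc2ccccc2)OC1(C)C
F7 | step 4 | lithium boronate complex of F5 with F6 | CC1(C)O[B-](OC1(C)C)(COCc1ccccc1)[C@@H](OC(=O)c1c(C(C)C)cc(C(C)C)cc1C(C)C)Cc1cc(OC)c(OCc2ccccc2)c(OC)c1.[Li+]
F8 | step 6 | bromomagnesium vinyl boronate complex of 10 | COc1cc(C[C@@H]([B-]2(C=C)OC(C)(C)C(C)(C)O2)[C@H](COCc2ccccc2)Cc2cc(OC)c(OCc3ccccc3)c(OC)c2)cc(OC)c1OCc1ccccc1.[Mg+]Br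
F9 | step 6 | (3S,4R)-5-(4-benzyloxy-3,5-dimethoxyphenyl)-3-(4-benzyloxy-3,5-dimethoxybenzyl)-4-[(benzyloxy)methyl]pent-1-ene | COc1cc(C[C@@H](C=C)[C@H](COCc2ccccc2)Cc2cc(OC)c(OCc3ccccc3)c(OC)c2)cc(OC)c1OCc1ccccc1
F10 | step 6 | (2R,3R)-4-(benzyloxy)-2,3-bis(4-benzyloxy-3,5-dimethoxybenzyl)butanal | COc1cc(C[C@@H](C=O)[C@H](COCc2ccccc2)Cc2cc(OC)c(OCc3ccccc3)c(OC)c2)cc(OC)c1OCc1ccccc1
A1 | alternative 1 | 2-(4-benzyloxy-3,5-dimethoxyphenyl)-1,3-dithiane | COc1cc(C2SCCCS2)cc(OC)c1OCc1ccccc1
A2 | alternative 1 | (5R)-5-[(1R,2S,5R)-menthyloxy]furan-2(5H)-one | O=C1C=C[C@H](O[C@@H]2C[C@H](C)CC[C@H]2C(C)C)O1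
A3 | alternative 1 | 2-(benzyloxy)-5-(bromomethyl)-1,3-dimethoxybenzene | COc1cc(CBr)cc(OC)c1OCc1ccccc1
A4 | alternative 1 | (3R,4R,5R)-3-(4-benzyloxy-3,5-dimethoxybenzyl)-4-[2-(4-benzyloxy-3,5-dimethoxyphenyl)-1,3-dithian-2-yl]-5-[(1R,2S,5R)-menthyloxy]dihydrofuran-2(3H)-one | COc1cc(C2(SCCCS2)[C@@H]3[C@H](C(=O)O[C@H]3O[C@@H]4C[C@H](C)CC[C@H]4C(C)C)Cc5cc(OC)c(OCc6ccccc6)c(OC)c5)cc(OC)c1OCc1ccccc1
A5 | alternative 2 | bis(1,3-dioxoisoindolin-2-yl) (3R,4R)-3,4-bis[(tert-butyldimethylsilyloxy)methyl]hexanedioate | O=C(C[C@@H](CO[Si](C)(C)C(C)(C)C)[C@H](CO[Si](C)(C)C(C)(C)C)CC(=O)ON1C(=O)c2ccccc2C1=O)ON1C(=O)c2ccccc2C1=O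
A6 | alternative 2 | (2R,3R)-1,4-bis(4-benzyloxy-3,5-dimethoxyphenyl)-2,3-bis[(tert-butyldimethylsilyloxy)methyl]butane | COc1cc(C[C@@H](CO[Si](C)(C)C(C)(C)C)[C@H](CO[Si](C)(C)C(C)(C)C)Cc2cc(OC)c(OCc3ccccc3)c(OC)c2)cc(OC)c1OCc1ccccc1
A7 | alternative 3 | methyl (1S,5R)-2-oxo-3-oxabicyclo[3.1.0]hexane-1-carboxylate | O=C1OC[C@@H]2C[C@]12C(=O)OC
A8 | alternative 3 | (4-benzyloxy-3,5-dimethoxyphenyl)magnesium bromide | COc1cc([Mg]Br)cc(OC)c1OCc1ccccc1
A9 | alternative 3 | methyl (3R,4R)-3,4-bis(4-benzyloxy-3,5-dimethoxybenzyl)-2-oxotetrahydrofuran-3-carboxylate | COc1cc(C[C@H]2COC(=O)[C@]2(C(=O)OC)Cc3cc(OC)c(OCc4ccccc4)c(OC)c3)cc(OC)c1OCc1ccccc1
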